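Ring positions used throughout: ring A is the benzoyl ring (C1 bears the ester carbonyl, C2 heptyl, C4 methoxy, C6 hydroxyl); ring B is the benzoic acid ring (C1 bears CO2H, C2 methoxy, C4 the ester oxygen, C6 pentyl).

## Analysis of the target

The target 18 is a depside: two benzene rings joined through an aryl ester, with no stereocentre and no ring other than the two arenes. Ring A carries heptyl at C2, methoxy at C4 and a free hydroxyl at C6; ring B carries methoxy at C2, the ester oxygen at C4 and pentyl at C6, around a free carboxyl at C1. The sensitive groups are the aryl ester, which is an activated ester and will not tolerate hydroxide, alkoxide or amine nucleophiles once formed, the ring B carboxylic acid, which sits between two ortho substituents on an oxygenated ring and can lose CO2 when heated in acid, and the two methyl ethers that must stay while one phenol ends free. Two things make the synthesis hard. The acyl carbon on ring A is flanked by heptyl and by oxygen, so any esterification through a tetrahedral intermediate at that carbon is slow, and on each ring two oxygen functions of the same kind must be told apart (OMe against OH on ring A, OMe against O-acyl on ring B). The strategy rests on one feature of ring B: C4, the carbon bonded to the ester oxygen, has hydrogen at both C3 and C5 and is the only ring B position without an ortho substituent. That makes it the position a sterically governed C–H borylation selects, and it lets the O–C4 bond be formed at an unhindered aryl carbon, away from the crowded acyl carbon of ring A.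

## Retrosynthetic reasoning

**18 ⇒ 17.** The last operation should only uncover functional groups. Target 18 is traced to 17, in which the ring A hydroxyl is a methoxymethyl ether and the ring B carboxyl a tert-butyl ester. Both masks leave by acid-promoted C–O ionisation, so no base or nucleophile meets the aryl ester and one treatment removes both. Benzyl-type masks were not chosen because their phenyl rings would compete in the C–H borylation used on ring B.

**17 ⇒ 8 + 16.** The ester is cut between the ester oxygen and C4 of ring B, not between the acyl carbon and oxygen. This turns the hindered acid 8 from a poor acyl donor into an oxygen nucleophile: its carboxylate oxygens remain accessible although C1 of ring A is shielded on both sides. The electrophilic partner is the boronic acid 16, whose boron sits on the unhindered C4. The forward reaction is a copper-mediated aerobic coupling that must form the aryl–oxygen bond faster than the boronic acid is consumed by hydroxylation, homocoupling or protodeboronation.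

**16 ⇒ 15 ⇒ 13 + 14.** The C4–B bond is cut back to a C–H bond. In 13 the three ring hydrogens differ sterically: C3–H lies next to methoxy, C5–H next to pentyl, and only C4–H has two hydrogen neighbours. An iridium-catalysed borylation with 14 should therefore deliver boron to C4 alone, giving 15, and mild cleavage of the diol ester gives 16. No oxygen is ever installed or differentiated on ring B: the ester oxygen of the target comes from ring A's carboxyl.

**13 ⇒ 10 + 11, 10 ⇒ 9.** The pentyl chain is cut at the bond between its first and second carbon. The methyl group of 10 is acidified by the ortho ester, so lateral deprotonation and alkylation with 11 builds the chain in one step. The tert-butyl ester serves three purposes: it is too hindered for the benzylic anion to attack, it is inert to the borylation, and it is the final protecting group. It is put on acid 9 by O-alkylation, which avoids the hindered acyl carbon. The C2 methoxy of ring B is bought with 9.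

**8 ⇒ 7 ⇒ 6 ⇒ 5.** The ring A carboxyl is carried as an aldehyde until the end of this branch. The formyl group of 5 directs chelation-controlled cleavage of only the ortho methyl ether (giving 6), which settles OMe against OH on ring A. With the carboxyl still masked, the phenol of 6 can be protected (giving 7) without any competition from a carboxylate. A mild aldehyde oxidation then gives 8.

**5 ⇒ 3 ⇒ 1 + 2.** The formyl carbon is cut from C1 of ring A. In 3 the position between heptyl and methoxy is para to the other methoxy and is the preferred site of electrophilic formylation, which proceeds through iminium salt 4. Arene 3 is cut at the aryl–alkyl bond to the bromide 1 and the Grignard reagent 2, a one-step cross-coupling.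

## Alternatives that were turned down

**Alternative 1:** Ring B would be built from acyclic material, cutting the C1–C6 and C2–C3 bonds of ring B. Dibenzyl malonate A1 adds in a Michael sense to (E)-non-3-en-2-one A2, and the methyl ketone enolate then closes onto one ester (Claisen condensation). This should give the racemic trans cyclohexenone A3, benzyl 2-hydroxy-4-oxo-6-pentylcyclohex-2-ene-1-carboxylate, in one pot.
- For: both components are cheap, no precious metal is needed, and the ring B skeleton arrives with its carboxyl in one operation. On material cost it is stronger than the chosen route.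
- Against: A3 must still be dehydrogenated to the arene A4, benzyl 2,4-dihydroxy-6-pentylbenzoate, which has two free hydroxyls. The target needs methyl on the C2 oxygen (hydrogen-bonded to the ester, the less reactive one) and acyl on the C4 oxygen, so C4 must be blocked, C2 methylated and C4 freed. The ester must then still be made by acylating a phenol with the hindered acid 8.
- Comparison: the chosen route buys the C2 methoxy in 9, selects C4 by sterics, reaches the coupling partner 16 in four steps and forms the ester on the aryl side. Alternative 1 solves neither of the two structural problems.

**Alternative 2:** Ring A would be formed last, on the finished ester, cutting the C1–C2 bond of ring A. In the ring B aryl 3,5,7-trioxotetradecanoate A5 the C2 methylene adds to the C7 ketone; dehydration and enolisation should give the 6-heptyl-2,4-dihydroxybenzoate A6 (benzyl ester on ring B).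
- For: the ester is made while the acyl group is still an unhindered chain, so the steric problem is avoided as completely as in the chosen route, and the closure follows the biosynthetic pattern.
- Against: A5 is an aryl ester of a β-keto acid, and its aryloxide is a good leaving group. Lactonisation of the C5 enol onto C1 (to a hydroxypyranone) and Claisen closure from C6 onto C1 both expel the ring B phenoxide, destroying the bond the route depends on. Building A5 also needs a ring B phenol with differentiated oxygens, the same problem as in Alternative 1, plus a masked polyketone chain. A6 then needs selective methylation at C4 of ring A and a hydrogenolysis.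
- Comparison: it is longer, and its key step puts the ester itself at risk. In the chosen key step the competing processes consume only excess boronic acid.

**Alternative 3:** The ring B carboxyl would be introduced last, cutting the bond between C1 of ring B and the carboxyl carbon. The depside aryl iodide A7 would undergo hydroxycarbonylation catalysed by Pd(OAc)2 and Xantphos to give acid A8, the C6 benzyl ether of the target, followed by hydrogenolysis.
- For: ring B never carries a carboxyl through the route, so no ester protecting group is needed there and decarboxylation cannot occur on the way. On this point it is stronger than the chosen route, which carries a tert-butyl ester from step 6.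
- Against: the iodine of A7 lies between pentyl and methoxy, so oxidative addition and acyl formation are slow. The aqueous base of a hydroxycarbonylation threatens the aryl ester at the temperatures needed. A7 must itself come from acylating an iodophenol with the hindered ring A acid, and that iodophenol needs a regioselective iodination among three activated positions and a mono-methylation of a symmetric diol.
- Comparison: both the hindered esterification and the oxygen differentiation on ring B stay unsolved, whereas the chosen route removes both with one C–H borylation and one aryl–oxygen coupling.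

Key step: step 10

Assumption: 2 is used as its commercial solution in diethyl ether; the target has no stereocentre, so nothing has to be controlled stereochemically.

## Route

Step 1
Reactants: 1 1-bromo-3,5-dimethoxybenzene; 2 heptylmagnesium bromide
Product: 3 1-heptyl-3,5-dimethoxybenzene
Conditions: NiCl2(dppp) (2 mol %), Et2O, 0 °C → reflux
Reagents that add atoms: none
Why: Kumada–Corriu coupling; the chelating diphosphine on nickel makes reductive elimination of the aryl–alkyl pair faster than β-hydride elimination of the primary alkyl group, and the methyl ethers are inert.

Step 2
Reactants: 3 1-heptyl-3,5-dimethoxybenzene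
Product: 5 2-heptyl-4,6-dimethoxybenzaldehyde, via iminium chloride 4 (not isolated)
Conditions: POCl3 (1.5 equiv), DMF, 0 → 70 °C; then H2O, rt
Reagents that add atoms: N,N-dimethylformamide CN(C)C=O; water O
Why: Vilsmeier–Haack formylation; the chloroiminium electrophile should attack C2 of 3, para to one methoxy and ortho to the other, in preference to the position enclosed by both methoxy groups, and water hydrolyses iminium salt 4 to the aldehyde.

Step 3
Reactants: 5 2-heptyl-4,6-dimethoxybenzaldehyde
Product: 6 2-heptyl-6-hydroxy-4-methoxybenzaldehyde
Conditions: BCl3 (1.2 equiv), CH2Cl2, −78 → 0 °C; then H2O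
Reagents that add atoms: none
Why: Chelation-directed Lewis acid demethylation; BCl3 bridges the formyl oxygen and the ortho methoxy oxygen in a six-membered chelate, so chloride removes only that methyl group and the para methyl ether remains.

Step 4
Reactants: 6 2-heptyl-6-hydroxy-4-methoxybenzaldehyde
Product: 7 2-heptyl-4-methoxy-6-(methoxymethoxy)benzaldehyde
Conditions: MOMCl (2 equiv), i-Pr2NEt (3 equiv), CH2Cl2, 0 °C → rt
Reagents that add atoms: chloromethyl methyl ether COCCl
Why: O-alkylation of the phenol (methoxymethyl acetal formation); the oxocarbenium-like chloride is reactive enough for the hydrogen-bonded phenol, and with the carboxyl still at the aldehyde level there is no second acidic site.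

Step 5
Reactants: 7 2-heptyl-4-methoxy-6-(methoxymethoxy)benzaldehyde
Product: 8 2-heptyl-4-methoxy-6-(methoxymethoxy)benzoic acid
Conditions: NaClO2, NaH2PO4, 2-methyl-2-butene, t-BuOH/H2O, 0 °C → rt
Reagents that add atoms: sodium chlorite [Na+].[O-]Cl=O
Why: Pinnick oxidation; chlorous acid oxidises the hindered aldehyde through a small cyclic transition state, the alkene traps hypochlorous acid before it can chlorinate the electron-rich ring, and the phosphate buffer is mild enough for the acetal.

Step 6
Reactants: 9 2-methoxy-6-methylbenzoic acid
Product: 10 tert-butyl 2-methoxy-6-methylbenzoate
Conditions: Cl3CC(=NH)O-t-Bu (2 equiv), BF3·OEt2 (cat.), CH2Cl2/cyclohexane, rt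
Reagents that add atoms: tert-butyl 2,2,2-trichloroacetimidate CC(C)(C)OC(=N)C(Cl)(Cl)Cl
Why: Trichloroacetimidate tert-butylation; the new bond is made between the carboxyl oxygen and a tert-butyl cation equivalent, so the flanked acyl carbon is not attacked and the hindrance of the acid does not matter.

Step 7
Reactants: 10 tert-butyl 2-methoxy-6-methylbenzoate; 11 1-bromobutane
Product: 13 tert-butyl 2-methoxy-6-pentylbenzoate, via benzyllithium intermediate 12 (not isolated)
Conditions: LiN(i-Pr)2 (1.2 equiv), THF, −78 °C; then 11, DMPU, −78 → 0 °C
Reagents that add atoms: none
Why: Lateral lithiation and SN2 alkylation; the ortho ester stabilises the benzylic anion 12 as an extended enolate, the tert-butyl group keeps that anion from adding to the ester of a second molecule, and the primary bromide is alkylated at the benzylic carbon.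

Step 8
Reactants: 13 tert-butyl 2-methoxy-6-pentylbenzoate; 14 bis(pinacolato)diboron
Product: 15 tert-butyl 2-methoxy-6-pentyl-4-(4,4,5,5-tetramethyl-1,3,2-dioxaborolan-2-yl)benzoate
Conditions: [Ir(OMe)(cod)]2 (1.5 mol %), 4,4'-di-tert-butyl-2,2'-bipyridine (3 mol %), MTBE, 80 °C
Reagents that add atoms: none
Why: Iridium-catalysed aromatic C–H borylation; the bulky tris(boryl) complex of trivalent iridium activates only C–H bonds without an ortho substituent, and in 13 that is C4–H alone (C3–H adjoins methoxy, C5–H adjoins pentyl).

Step 9
Reactants: 15 tert-butyl 2-methoxy-6-pentyl-4-(4,4,5,5-tetramethyl-1,3,2-dioxaborolan-2-yl)benzoate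
Product: 16 (4-tert-butoxycarbonyl-3-methoxy-5-pentylphenyl)boronic acid
Conditions: NaIO4 (3 equiv), NH4OAc (3 equiv), acetone/H2O, rt
Reagents that add atoms: water O
Why: Hydrolysis of the boronic ester driven by periodate cleavage of the released diol; the medium is close to neutral, so the tert-butyl ester should persist.

Step 10
Reactants: 8 2-heptyl-4-methoxy-6-(methoxymethoxy)benzoic acid; 16 (4-tert-butoxycarbonyl-3-methoxy-5-pentylphenyl)boronic acid
Product: 17 tert-butyl 4-{[2-heptyl-4-methoxy-6-(methoxymethoxy)benzoyl]oxy}-2-methoxy-6-pentylbenzoate
Conditions: Cu(OTf)2 (1.0 equiv), urea (1.0 equiv), 2,6-lutidine (2.0 equiv), 4 Å MS, EtOAc, dry air, 60 °C; 16 (2.5 equiv) added in two portions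
Reagents that add atoms: none
Why: Chan–Lam oxidative coupling, the closest known case being the Cu(OTf)2/urea O-arylation of benzoic acids with arylboronic acids under air. The carboxylate of 8 replaces triflate on divalent copper, and the triflic acid set free is held by 2,6-lutidine, which is added so that the methoxymethyl ether and the tert-butyl ester do not meet a strong acid. The aryl group of 16 then transmetalates from boron to copper, oxidation by a second divalent copper or by oxygen gives an aryl carboxylate complex of trivalent copper, and reductive elimination forms the bond between the carboxylate oxygen and C4 of ring B; monovalent copper is reoxidised by air. No ring is closed and no stereocentre is formed. The new bond is made at an aryl carbon with hydrogen at both neighbours (C3 and C5), so the crowding at C1 of ring A (heptyl at C2, OCH2OCH3 at C6) never has to pass through a tetrahedral intermediate, while the carboxylate, twisted out of the ring plane, stays an accessible ligand. Site selectivity is built into the partners: 8 has one acidic O–H and 16 one C–B bond. The selectivity the step needs is carboxylate arylation ahead of hydroxylation, homocoupling and protodeboronation of 16; sieves, dry air and the excess, portionwise addition of the unhindered boronic acid address it.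

Step 11
Reactants: 17 tert-butyl 4-{[2-heptyl-4-methoxy-6-(methoxymethoxy)benzoyl]oxy}-2-methoxy-6-pentylbenzoate
Product: 18 4-[(2-heptyl-6-hydroxy-4-methoxybenzoyl)oxy]-2-methoxy-6-pentylbenzoic acid (target)
Conditions: CF3CO2H/CH2Cl2 (1:3), H2O (5 equiv), 0 °C → rt
Reagents that add atoms: none
Why: Acidolysis of both masks; the tert-butyl ester ionises at the alkyl–oxygen bond and the acetal at its central carbon, neither path touches an acyl carbon, so the aryl ester and the methyl ethers should remain, and the solvent is removed without heating to avoid decarboxylation of ring B.

## Compound list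

1 | 1-bromo-3,5-dimethoxybenzene | COc1cc(Br)cc(OC)c1 | starting material
2 | heptylmagnesium bromide | CCCCCCC[Mg]Br | starting material
3 | 1-heptyl-3,5-dimethoxybenzene | CCCCCCCc1cc(OC)cc(OC)c1 | intermediate
4 | N-[(2-heptyl-4,6-dimethoxyphenyl)methylidene]-N-methylmethanaminium chloride | CCCCCCCc1cc(OC)cc(OC)c1C=[N+](C)C.[Cl-] | intermediate (not isolated)
5 | 2-heptyl-4,6-dimethoxybenzaldehyde | CCCCCCCc1cc(OC)cc(OC)c1C=O | intermediate
6 | 2-heptyl-6-hydroxy-4-methoxybenzaldehyde | CCCCCCCc1cc(OC)cc(O)c1C=O | intermediate
7 | 2-heptyl-4-methoxy-6-(methoxymethoxy)benzaldehyde | CCCCCCCc1cc(OC)cc(OCOC)c1C=O | intermediate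
8 | 2-heptyl-4-methoxy-6-(methoxymethoxy)benzoic acid | CCCCCCCc1cc(OC)cc(OCOC)c1C(=O)O | intermediate
9 | 2-methoxy-6-methylbenzoic acid | COc1cccc(C)c1C(=O)O | starting material
10 | tert-butyl 2-methoxy-6-methylbenzoate | COc1cccc(C)c1C(=O)OC(C)(C)C | intermediate
11 | 1-bromobutane | CCCCBr | starting material
12 | tert-butyl 2-(lithiomethyl)-6-methoxybenzoate | [Li]Cc1cccc(OC)c1C(=O)OC(C)(C)C | intermediate (not isolated)
13 | tert-butyl 2-methoxy-6-pentylbenzoate | CCCCCc1cccc(OC)c1C(=O)OC(C)(C)C | intermediate
14 | bis(pinacolato)diboron | CC1(C)OB(OC1(C)C)B1OC(C)(C)C(C)(C)O1 | starting material
15 | tert-butyl 2-methoxy-6-pentyl-4-(4,4,5,5-tetramethyl-1,3,2-dioxaborolan-2-yl)benzoate | CCCCCc1cc(B2OC(C)(C)C(C)(C)O2)cc(OC)c1C(=O)OC(C)(C)C | intermediate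
16 | (4-tert-butoxycarbonyl-3-methoxy-5-pentylphenyl)boronic acid | CCCCCc1cc(B(O)O)cc(OC)c1C(=O)OC(C)(C)C | intermediate
17 | tert-butyl 4-{[2-heptyl-4-methoxy-6-(methoxymethoxy)benzoyl]oxy}-2-methoxy-6-pentylbenzoate | CCCCCCCc1cc(OC)cc(OCOC)c1C(=O)Oc1cc(CCCCC)c(C(=O)OC(C)(C)C)c(OC)c1 | intermediate
18 | 4-[(2-heptyl-6-hydroxy-4-methoxybenzoyl)oxy]-2-methoxy-6-pentylbenzoic acid | CCCCCCCc1cc(OC)cc(O)c1C(=O)Oc1cc(CCCCC)c(C(=O)O)c(OC)c1 | target

## Step count and least certain steps

Total: 11 steps. Longest linear sequence: 7 steps (steps 1–5, 10, 11); the ring B branch (steps 6–9) joins at step 10.

**Step 10 (key step).** The copper cycle with the bulky, twisted carboxylate may be slower than copper-mediated hydroxylation of the boronic acid by traces of water, further arylation of the phenol so formed, oxidative homocoupling and protodeboronation. If the buffering is insufficient, Lewis-acid-assisted ionisation could also remove the acetal or the tert-butyl group. The fallback gives up the aryl-side bond formation and accepts the slow acyl transfer of the classical depside esterification. It sets out from 16: oxidation of the C–B bond (H2O2, NaHCO3, THF/H2O, 0 °C) should give tert-butyl 4-hydroxy-2-methoxy-6-pentylbenzoate F1. This phenol is acylated with acid 8 by carbodiimide activation (dicyclohexylcarbodiimide, 4-(dimethylamino)pyridine, CH2Cl2, rt → 40 °C). The sequence returns to the route at 17.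

**Step 8.** Conversion of a trisubstituted, fairly electron-rich arene may stall as the catalyst decays, and borylation at the benzylic CH2 of the pentyl chain or next to the small methoxy group may accompany the C4 process. The fallback sets out from 13 and reaches the boronate through a halide:
- Sterically governed C–H silylation ([Ir(OMe)(cod)]2, 2,4,7-trimethyl-1,10-phenanthroline, HSiMe(OSiMe3)2, cyclohexene, THF, 100 °C) should give tert-butyl 2-methoxy-4-[methylbis(trimethylsilyloxy)silyl]-6-pentylbenzoate F2.
- Fluoride-assisted ipso bromination (AgF, N-bromosuccinimide, MeCN, rt) should give tert-butyl 4-bromo-2-methoxy-6-pentylbenzoate F3.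
- Miyaura borylation with 14 (Pd(dppf)Cl2, KOAc, dioxane, 80 °C) returns to the route at 15.

**Step 7.** The benzylic anion may add to the ester of unreacted 10 (self-condensation), proton exchange between product and anion may lead to double alkylation, and the SN2 step with a primary bromide may be slow at low temperature. The fallback removes the electrophilic ester from the alkylation. It sets out from acid 9, whose dianion (LiN(i-Pr)2, 2.2 equiv, THF, −78 → 0 °C) is alkylated with 11 to give 2-methoxy-6-pentylbenzoic acid F4. Esterification of F4 under the conditions of step 6 returns to the route at 13.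

**Step 2.** Competing attack at the position between the two methoxy groups of 3 would erode the regiochemical purity of the aldehyde. The fallback separates the choice of position from the introduction of carbon. It sets out from 3: bromination (N-bromosuccinimide, MeCN, 0 °C) should give 2-bromo-1-heptyl-3,5-dimethoxybenzene F5, a bromide that can be purified before the carbon is added. Bromine–lithium exchange (n-BuLi, THF, −78 °C) and quenching with DMF return to the route at 5.

**Step 11.** The tert-butyl and methoxymethyl cations, or the formaldehyde released, may alkylate the electron-rich ring A phenol, and prolonged acid may start decarboxylation of ring B. The fallback removes the two masks separately and without free protic acid. It sets out from 17: ZnBr2 and propane-1-thiol (CH2Cl2, 0 °C) should transfer the methoxymethyl group to sulfur and give tert-butyl 4-[(2-heptyl-6-hydroxy-4-methoxybenzoyl)oxy]-2-methoxy-6-pentylbenzoate F6. Me3SiOTf and 2,6-lutidine (CH2Cl2, 0 °C), followed by aqueous work-up, then cleave the tert-butyl ester through its silyl ester and return to the route at 18.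

## Further compounds

F1 | step 10 | tert-butyl 4-hydroxy-2-methoxy-6-pentylbenzoate | CCCCCc1cc(O)cc(OC)c1C(=O)OC(C)(C)C
F2 | step 8 | tert-butyl 2-methoxy-4-[methylbis(trimethylsilyloxy)silyl]-6-pentylbenzoate | CCCCCc1cc([Si](C)(O[Si](C)(C)C)O[Si](C)(C)C)cc(OC)c1C(=O)OC(C)(C)C
F3 | step 8 | tert-butyl 4-bromo-2-methoxy-6-pentylbenzoate | CCCCCc1cc(Br)cc(OC)c1C(=O)OC(C)(C)C
F4 | step 7 | 2-methoxy-6-pentylbenzoic acid | CCCCCc1cccc(OC)c1C(=O)O
F5 | step 2 | 2-bromo-1-heptyl-3,5-dimethoxybenzene | CCCCCCCc1cc(OC)cc(OC)c1Br
F6 | step 11 | tert-butyl 4-[(2-heptyl-6-hydroxy-4-methoxybenzoyl)oxy]-2-methoxy-6-pentylbenzoate | CCCCCCCc1cc(OC)cc(O)c1C(=O)Oc1cc(CCCCC)c(C(=O)OC(C)(C)C)c(OC)c1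
A1 | alternative 1 | dibenzyl malonate | O=C(CC(=O)OCc1ccccc1)OCc1ccccc1
A2 | alternative 1 | (E)-non-3-en-2-one | CCCCC/C=C/C(C)=O
A3 | alternative 1 | racemic trans-benzyl 2-hydroxy-4-oxo-6-pentylcyclohex-2-ene-1-carboxylate (one enantiomer drawn) | CCCCC[C@@H]1CC(=O)C=C(O)[C@H]1C(=O)OCc1ccccc1
A4 | alternative 1 | benzyl 2,4-dihydroxy-6-pentylbenzoate | CCCCCc1cc(O)cc(O)c1C(=O)OCc1ccccc1
A5 | alternative 2 | benzyl 2-methoxy-6-pentyl-4-[(3,5,7-trioxotetradecanoyl)oxy]benzoate | CCCCCCCC(=O)CC(=O)CC(=O)CC(=O)Oc1cc(CCCCC)c(C(=O)OCc2ccccc2)c(OC)c1
A6 | alternative 2 | benzyl 4-[(6-heptyl-2,4-dihydroxybenzoyl)oxy]-2-methoxy-6-pentylbenzoate | CCCCCCCc1cc(O)cc(O)c1C(=O)Oc1cc(CCCCC)c(C(=O)OCc2ccccc2)c(OC)c1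
A7 | alternative 3 | 4-iodo-3-methoxy-5-pentylphenyl 2-(benzyloxy)-6-heptyl-4-methoxybenzoate | CCCCCCCc1cc(OC)cc(OCc2ccccc2)c1C(=O)Oc1cc(CCCCC)c(I)c(OC)c1
A8 | alternative 3 | 4-{[2-(benzyloxy)-6-heptyl-4-methoxybenzoyl]oxy}-2-methoxy-6-pentylbenzoic acid | CCCCCCCc1cc(OC)cc(OCc2ccccc2)c1C(=O)Oc1cc(CCCCC)c(C(=O)O)c(OC)c1
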